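## Retrosynthetic overview

1. The last C=C (C11=C12, carotenoid numbering) comes from a Wittig union of an east C30 polyenyl phosphonium salt with a west C20 epoxy-trienal; one desilylation then frees the third tertiary alcohol.
2. East half: C30 salt ⇐ C10 dialdehyde + C20 phosphonium salt ⇐ two C5-phosphonate (HWE) extensions of an α-branched aldehyde ⇐ (R)-lavandulol (Evans deconjugative prenylation, then double Markovnikov hydration).
3. West half: C20 trienal ⇐ C2 and C5 HWE extensions of a trans-epoxy methyl ketone ⇐ Darzens-type pair of steps (chloroacetone aldol to an anti-chlorohydrin, then intramolecular O-alkylation by the aldol hydroxyl) ⇐ α-branched aldehyde ⇐ (S)-lavandulol.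
4. Ring order: the oxirane is the only ring; it is closed once, in the west branch, and carried unchanged to the end.

Assumption: positions use carotenoid numbering (oxirane = C3–C4; the SMILES reads as 2R,3R,4R,2′S, all-E), and 2,7-dimethylocta-2,4,6-trienedial, the C5 phosphonate and both 4-benzyl-oxazolidin-2-ones are taken as commercial.

## West branch (steps 1–15)

Step 1
Reactants: 1 (S)-4-benzyl-1,3-oxazolidin-2-one; 2 3-methylbut-2-enoyl chloride
Product: 3 (4S)-4-benzyl-3-(3-methylbut-2-enoyl)-1,3-oxazolidin-2-one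
Conditions: n-BuLi, THF, −78 °C; then 2, −78 → 0 °C
Reagents that add atoms: none
Why: N-acylation of the lithiated Evans auxiliary by the acid chloride attaches the chiral controller.

Step 2
Reactants: 3 N-senecioyl imide; 4 1-bromo-3-methylbut-2-ene (prenyl bromide)
Product: 5 (4S)-4-benzyl-3-[(2S)-5-methyl-2-(prop-1-en-2-yl)hex-4-enoyl]-1,3-oxazolidin-2-one
Conditions: NaN(SiMe3)2, THF, −78 °C; then 4, −78 → −20 °C
Reagents that add atoms: none
Why: Evans deconjugative alkylation, in which γ-deprotonation gives the chelated (Z)-dienolate that is prenylated at Cα on the face opposite the benzyl group, setting the future C2 centre and leaving an isopropenyl group.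

Step 3
Reactants: 5 alkylated imide
Product: 6 (S)-lavandulol [(2S)-5-methyl-2-(prop-1-en-2-yl)hex-4-en-1-ol]
Conditions: LiBH4, H2O (1 equiv), Et2O, 0 °C
Reagents that add atoms: none
Why: Reductive cleavage of the imide gives the primary alcohol without touching either alkene or the stereocentre and returns auxiliary 1.

Step 4
Reactants: 6 (S)-lavandulol
Product: 7 triethyl{[(2S)-5-methyl-2-(prop-1-en-2-yl)hex-4-en-1-yl]oxy}silane
Conditions: Et3SiCl, imidazole, CH2Cl2, 0 °C
Reagents that add atoms: chlorotriethylsilane CC[Si](Cl)(CC)CC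
Why: Silylation masks the primary hydroxyl so that it cannot add intramolecularly to a mercurinium ion of the prenyl alkene in the next step.

Step 5
Reactants: 7 lavandulyl silyl ether
Product: 9 (3R)-2,6-dimethyl-3-[(triethylsilyloxy)methyl]hept-5-en-2-ol, via organomercury acetate 8 (not isolated)
Conditions: Hg(OAc)2 (1.0 equiv), THF/H2O 1:1, 0 °C; then NaBH4, 3 M NaOH, 0 °C
Reagents that add atoms: water O; Hg(OAc)2 CC(=O)O[Hg]OC(C)=O (its atoms stay only in 8)
Why: Markovnikov oxymercuration–demercuration, in which the 1,1-disubstituted alkene reacts far faster than the trisubstituted prenyl alkene, so one equivalent of Hg(OAc)2 hydrates only the isopropenyl group.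

Step 6
Reactants: 9 tertiary alcohol
Product: 10 (3R)-2,6-dimethyl-2-(triethylsilyloxy)-3-[(triethylsilyloxy)methyl]hept-5-ene
Conditions: Et3SiOTf, 2,6-lutidine, CH2Cl2, −78 → 0 °C
Reagents that add atoms: triethylsilyl triflate CC[Si](CC)(CC)OS(=O)(=O)C(F)(F)F
Why: The silyl triflate silylates the hindered tertiary alcohol, which must be blocked to prevent retro-aldol cleavage of the coming β-oxy aldehyde.

Step 7
Reactants: 10 bis(silyl) ether
Product: 11 (2S)-5-methyl-2-[2-(triethylsilyloxy)propan-2-yl]hex-4-enal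
Conditions: (COCl)2, DMSO, CH2Cl2, −78 → −40 °C; then Et3N, −78 → 0 °C
Reagents that add atoms: none
Why: Swern conditions convert a primary triethylsilyl ether directly into the aldehyde (chlorosulfonium-induced O–Si cleavage, then the usual ylide fragmentation) while the tertiary silyl ether and the α-stereocentre stay intact at low temperature.

Step 8
Reactants: 11 aldehyde; 12 chloroacetone (1-chloropropan-2-one)
Product: 13 (3R,4R,5R)-3-chloro-4-hydroxy-8-methyl-5-[2-(triethylsilyloxy)propan-2-yl]non-7-en-2-one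
Conditions: 12 (5 equiv), (R)-N-[(1R,2R)-2-hydroxy-1,2-diphenylethyl]pyrrolidine-2-carboxamide (20 mol%), THF, 0 °C, 72 h
Reagents that add atoms: none
Why: Enamine-catalysed direct aldol addition (Houk–List transition state) of chloroacetone through its chlorinated carbon gives the anti-chlorohydrin, and the D-prolinamide selects the aldehyde face that the Felkin–Anh model also favours (attack anti to the CMe2OSiEt3 group), so C3 is set as R and C4 as the chloride that will be inverted.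

Step 9
Reactants: 13 anti-chlorohydrin
Product: 14 1-[(2S,3R)-3-[(3R)-2,6-dimethyl-2-(triethylsilyloxy)hept-5-en-3-yl]oxiran-2-yl]ethan-1-one
Conditions: Et3N, CH2Cl2, rt
Reagents that add atoms: none
Why: Completion of the Darzens sequence, in which the aldol hydroxyl displaces the α-chloride intramolecularly (SN2, inversion at C4), so the anti-chlorohydrin gives only the trans (3R,4R) oxirane of the target.

Step 10
Reactants: 14 epoxy ketone; 15 triethyl phosphonoacetate
Product: 16 ethyl (2E)-3-[(2R,3R)-3-[(3R)-2,6-dimethyl-2-(triethylsilyloxy)hept-5-en-3-yl]oxiran-2-yl]but-2-enoate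
Conditions: 15, NaH, THF, 0 °C → rt; chromatography
Reagents that add atoms: none
Why: Horner–Wadsworth–Emmons olefination of the methyl ketone places the ester trans to the bulky oxiranyl group (E), and the minor Z isomer is removed by chromatography.

Step 11
Reactants: 16 epoxy enoate
Product: 17 (2E)-3-[(2R,3R)-3-[(3R)-2,6-dimethyl-2-(triethylsilyloxy)hept-5-en-3-yl]oxiran-2-yl]but-2-en-1-ol
Conditions: iBu2AlH, CH2Cl2, −78 °C; aq. KNaC4H4O6
Reagents that add atoms: none
Why: 1,2-Reduction of the enoate by the aluminium hydride at −78 °C gives the allylic alcohol faster than the epoxide or silyl ether can react.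

Step 12
Reactants: 17 allylic alcohol
Product: 18 (2E)-3-[(2R,3R)-3-[(3R)-2,6-dimethyl-2-(triethylsilyloxy)hept-5-en-3-yl]oxiran-2-yl]but-2-enal
Conditions: MnO2, CH2Cl2, rt
Reagents that add atoms: none
Why: MnO2 oxidises only the allylic alcohol under neutral conditions that the vinyl epoxide tolerates.

Step 13
Reactants: 18 epoxy enal; 19 triethyl 3-methyl-4-phosphonocrotonate [ethyl (2E)-4-(diethoxyphosphoryl)-3-methylbut-2-enoate]
Product: 20 ethyl (2E,4E,6E)-7-[(2R,3R)-3-[(3R)-2,6-dimethyl-2-(triethylsilyloxy)hept-5-en-3-yl]oxiran-2-yl]-3-methylocta-2,4,6-trienoate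
Conditions: 19, LiN(SiMe3)2, THF, −78 → 0 °C
Reagents that add atoms: none
Why: Vinylogous Horner–Wadsworth–Emmons reaction forms the new C7=C8 bond E and brings C9=C10 in E from the reagent (minor 2Z isomer removed by chromatography).

Step 14
Reactants: 20 trienoate
Product: 21 (2E,4E,6E)-7-[(2R,3R)-3-[(3R)-2,6-dimethyl-2-(triethylsilyloxy)hept-5-en-3-yl]oxiran-2-yl]-3-methylocta-2,4,6-trien-1-ol
Conditions: iBu2AlH, CH2Cl2, −78 °C; aq. KNaC4H4O6
Reagents that add atoms: none
Why: Low-temperature 1,2-reduction of the conjugated ester to the allylic alcohol, as in step 11.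

Step 15
Reactants: 21 trienol
Product: 22 (2E,4E,6E)-7-[(2R,3R)-3-[(3R)-2,6-dimethyl-2-(triethylsilyloxy)hept-5-en-3-yl]oxiran-2-yl]-3-methylocta-2,4,6-trienal
Conditions: MnO2, CH2Cl2, rt
Reagents that add atoms: none
Why: Neutral allylic oxidation with MnO2 gives the west C20 aldehyde without acid that would open the vinyl epoxide.

## East branch (steps 16–31)

Step 16
Reactants: 23 (R)-4-benzyl-1,3-oxazolidin-2-one; 2 3-methylbut-2-enoyl chloride
Product: 24 (4R)-4-benzyl-3-(3-methylbut-2-enoyl)-1,3-oxazolidin-2-one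
Conditions: n-BuLi, THF, −78 °C; then 2, −78 → 0 °C
Reagents that add atoms: none
Why: N-acylation of the lithiated enantiomeric Evans auxiliary, as in step 1.

Step 17
Reactants: 24 N-senecioyl imide; 4 prenyl bromide
Product: 25 (4R)-4-benzyl-3-[(2R)-5-methyl-2-(prop-1-en-2-yl)hex-4-enoyl]-1,3-oxazolidin-2-one
Conditions: NaN(SiMe3)2, THF, −78 °C; then 4, −78 → −20 °C
Reagents that add atoms: none
Why: Evans deconjugative α-prenylation of the (Z)-dienolate anti to the benzyl group, giving the mirror-image centre that becomes C2′.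

Step 18
Reactants: 25 alkylated imide
Product: 26 (R)-lavandulol [(2R)-5-methyl-2-(prop-1-en-2-yl)hex-4-en-1-ol]
Conditions: LiBH4, H2O (1 equiv), Et2O, 0 °C
Reagents that add atoms: none
Why: Reductive removal of the auxiliary to the primary alcohol, as in step 3.

Step 19
Reactants: 26 (R)-lavandulol
Product: 27 (3S)-3-(hydroxymethyl)-2,6-dimethylheptane-2,6-diol
Conditions: Co(acac)2 (20 mol%), PhSiH3 (4 equiv), O2 (1 atm), THF, rt
Reagents that add atoms: dioxygen O=O
Why: Mukaiyama hydration (hydrogen-atom transfer from a cobalt hydride, then O2 capture) turns both alkenes into tertiary alcohols through tertiary radicals, so no cationic cyclic-ether formation occurs and the stereocentre is untouched.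

Step 20
Reactants: 27 triol
Product: 28 (3S)-2,6-dimethyl-2,6-bis(triethylsilyloxy)-3-[(triethylsilyloxy)methyl]heptane
Conditions: Et3SiOTf (4 equiv), 2,6-lutidine, CH2Cl2, −78 → 0 °C
Reagents that add atoms: triethylsilyl triflate CC[Si](CC)(CC)OS(=O)(=O)C(F)(F)F
Why: Exhaustive silylation with the silyl triflate protects both tertiary alcohols and sets up the primary ether for direct oxidation.

Step 21
Reactants: 28 tris(silyl) ether
Product: 29 (2R)-5-methyl-5-(triethylsilyloxy)-2-[2-(triethylsilyloxy)propan-2-yl]hexanal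
Conditions: (COCl)2, DMSO, CH2Cl2, −78 → −40 °C; then Et3N, −78 → 0 °C
Reagents that add atoms: none
Why: Swern oxidation selective for the primary triethylsilyl ether, as in step 7, gives the aldehyde with both tertiary silyl ethers in place.

Step 22
Reactants: 29 aldehyde; 19 triethyl 3-methyl-4-phosphonocrotonate
Product: 30 ethyl (2E,4E,6S)-3,9-dimethyl-9-(triethylsilyloxy)-6-[2-(triethylsilyloxy)propan-2-yl]deca-2,4-dienoate
Conditions: 19, LiN(SiMe3)2, THF, −78 → 0 °C
Reagents that add atoms: none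
Why: Vinylogous Horner–Wadsworth–Emmons reaction forms C3′=C4′ E with a stabilised, weakly basic anion that does not epimerise the α-centre.

Step 23
Reactants: 30 dienoate
Product: 31 (2E,4E,6S)-3,9-dimethyl-9-(triethylsilyloxy)-6-[2-(triethylsilyloxy)propan-2-yl]deca-2,4-dien-1-ol
Conditions: iBu2AlH, CH2Cl2, −78 °C; aq. KNaC4H4O6
Reagents that add atoms: none
Why: 1,2-Reduction of the conjugated ester to the allylic alcohol.

Step 24
Reactants: 31 dienol
Product: 32 (2E,4E,6S)-3,9-dimethyl-9-(triethylsilyloxy)-6-[2-(triethylsilyloxy)propan-2-yl]deca-2,4-dienal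
Conditions: MnO2, CH2Cl2, rt
Reagents that add atoms: none
Why: Selective allylic oxidation with MnO2.

Step 25
Reactants: 32 dienal; 19 triethyl 3-methyl-4-phosphonocrotonate
Product: 33 ethyl (2E,4E,6E,8E,10S)-3,7,13-trimethyl-13-(triethylsilyloxy)-10-[2-(triethylsilyloxy)propan-2-yl]tetradeca-2,4,6,8-tetraenoate
Conditions: 19, LiN(SiMe3)2, THF, −78 → 0 °C
Reagents that add atoms: none
Why: A second vinylogous Horner–Wadsworth–Emmons extension forms C7′=C8′ E and completes the C20 chain.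

Step 26
Reactants: 33 tetraenoate
Product: 34 ethyl (2E,4E,6E,8E,10S)-13-hydroxy-10-(2-hydroxypropan-2-yl)-3,7,13-trimethyltetradeca-2,4,6,8-tetraenoate
Conditions: Bu4NF, THF, rt → 40 °C
Reagents that add atoms: none
Why: Fluoride desilylation frees both tertiary alcohols at the robust ester stage, before the acidic phosphonium-salt formations.

Step 27
Reactants: 34 diol ester
Product: 35 (2E,4E,6E,8E,10S)-10-(2-hydroxypropan-2-yl)-3,7,13-trimethyltetradeca-2,4,6,8-tetraene-1,13-diol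
Conditions: iBu2AlH (5 equiv), THF/CH2Cl2, −78 → −20 °C; aq. KNaC4H4O6
Reagents that add atoms: none
Why: Ester 1,2-reduction, with two extra equivalents of hydride consumed by the free tertiary hydroxyls.

Step 28
Reactants: 35 triol
Product: 36 [(2E,4E,6E,8E,10S)-13-hydroxy-10-(2-hydroxypropan-2-yl)-3,7,13-trimethyltetradeca-2,4,6,8-tetraen-1-yl]triphenylphosphonium bromide
Conditions: PPh3·HBr, MeOH, rt
Reagents that add atoms: triphenylphosphine hydrobromide [Br-].[PH+](c1ccccc1)(c1ccccc1)c1ccccc1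
Why: Only the polyenylic primary alcohol ionises under this buffered acid (SN1-type substitution) and the cation is trapped by PPh3 at its terminus, while the tertiary alcohols survive.

Step 29
Reactants: 36 C20 phosphonium salt; 37 (2E,4E,6E)-2,7-dimethylocta-2,4,6-trienedial
Product: 38 (2E,4E,6E,8E,10E,12E,14E,16E,18S)-21-hydroxy-18-(2-hydroxypropan-2-yl)-2,7,11,15,21-pentamethyldocosa-2,4,6,8,10,12,14,16-octaenal
Conditions: 37 (3 equiv), NaOMe, MeOH/CH2Cl2, slow addition of 36, 0 °C → rt; then heptane, 80 °C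
Reagents that add atoms: none
Why: Wittig olefination with excess dialdehyde stops at mono-condensation (new C11′=C12′), and heating converts the hindered Z isomer into the all-E C30 aldehyde.

Step 30
Reactants: 38 C30 aldehyde
Product: 39 (2E,4E,6E,8E,10E,12E,14E,16E,18S)-18-(2-hydroxypropan-2-yl)-2,7,11,15,21-pentamethyldocosa-2,4,6,8,10,12,14,16-octaene-1,21-diol
Conditions: NaBH4, EtOH/THF, 0 °C
Reagents that add atoms: none
Why: Borohydride 1,2-reduction of the polyenal to the allylic alcohol.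

Step 31
Reactants: 39 C30 alcohol
Product: 40 [(2E,4E,6E,8E,10E,12E,14E,16E,18S)-21-hydroxy-18-(2-hydroxypropan-2-yl)-2,7,11,15,21-pentamethyldocosa-2,4,6,8,10,12,14,16-octaen-1-yl]triphenylphosphonium bromide
Conditions: PPh3·HBr, MeOH/CH2Cl2, rt, dark
Reagents that add atoms: triphenylphosphine hydrobromide [Br-].[PH+](c1ccccc1)(c1ccccc1)c1ccccc1
Why: SN1-type phosphonium salt formation through the polyenyl cation, as in step 28.

## Union (steps 32–33)

Step 32
Reactants: 40 C30 phosphonium salt; 22 west C20 epoxy-trienal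
Product: 41 triethylsilyl ether of the target at the C1 tertiary hydroxyl (beside the prenyl-bearing centre)
Conditions: NaOMe, MeOH/CH2Cl2, 0 °C → rt, dark; then EtOAc, 60 °C
Reagents that add atoms: none
Why: Wittig union forms C11=C12 under purely basic conditions that the vinyl epoxide tolerates, and mild heating turns the sterically hindered 11Z isomer into the all-E polyene.

Step 33
Reactants: 41 silyl ether
Product: 42 CNP0268815.3 (target)
Conditions: Bu4NF, THF, 0 °C → rt, dark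
Reagents that add atoms: none
Why: Fluoride cleaves the last triethylsilyl ether without acid, so the polyenyl epoxide and all four stereocentres are left as set.

## Compound list

1 | (S)-4-benzyl-1,3-oxazolidin-2-one | O=C1N[C@@H](Cc2ccccc2)CO1 | starting material
2 | 3-methylbut-2-enoyl chloride | CC(C)=CC(Cl)=O | starting material
3 | (4S)-4-benzyl-3-(3-methylbut-2-enoyl)-1,3-oxazolidin-2-one | CC(C)=CC(=O)N1[C@@H](Cc2ccccc2)COC1=O | intermediate
4 | 1-bromo-3-methylbut-2-ene (prenyl bromide) | CC(C)=CCBr | starting material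
5 | (4S)-4-benzyl-3-[(2S)-5-methyl-2-(prop-1-en-2-yl)hex-4-enoyl]-1,3-oxazolidin-2-one | CC(C)=CC[C@H](C(=O)N1[C@@H](Cc2ccccc2)COC1=O)C(C)=C | intermediate
6 | (S)-lavandulol, (2S)-5-methyl-2-(prop-1-en-2-yl)hex-4-en-1-ol | CC(C)=CC[C@H](CO)C(C)=C | intermediate
7 | triethyl{[(2S)-5-methyl-2-(prop-1-en-2-yl)hex-4-en-1-yl]oxy}silane | CC(C)=CC[C@H](CO[Si](CC)(CC)CC)C(C)=C | intermediate
8 | {(3R)-2-hydroxy-2,6-dimethyl-3-[(triethylsilyloxy)methyl]hept-5-en-1-yl}mercury acetate (both C2 epimers; not isolated) | CC(C)=CC[C@H](CO[Si](CC)(CC)CC)C(C)(O)C[Hg]OC(C)=O | intermediate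
9 | (3R)-2,6-dimethyl-3-[(triethylsilyloxy)methyl]hept-5-en-2-ol | CC(C)=CC[C@H](CO[Si](CC)(CC)CC)C(C)(C)O | intermediate
10 | (3R)-2,6-dimethyl-2-(triethylsilyloxy)-3-[(triethylsilyloxy)methyl]hept-5-ene | CC(C)=CC[C@H](CO[Si](CC)(CC)CC)C(C)(C)O[Si](CC)(CC)CC | intermediate
11 | (2S)-5-methyl-2-[2-(triethylsilyloxy)propan-2-yl]hex-4-enal | CC(C)=CC[C@H](C=O)C(C)(C)O[Si](CC)(CC)CC | intermediate
12 | chloroacetone (1-chloropropan-2-one) | CC(=O)CCl | starting material
13 | (3R,4R,5R)-3-chloro-4-hydroxy-8-methyl-5-[2-(triethylsilyloxy)propan-2-yl]non-7-en-2-one | CC(C)=CC[C@H]([C@@H](O)[C@@H](Cl)C(C)=O)C(C)(C)O[Si](CC)(CC)CC | intermediate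
14 | 1-[(2S,3R)-3-[(3R)-2,6-dimethyl-2-(triethylsilyloxy)hept-5-en-3-yl]oxiran-2-yl]ethan-1-one | CC(C)=CC[C@H]([C@H]1O[C@@H]1C(C)=O)C(C)(C)O[Si](CC)(CC)CC | intermediate
15 | triethyl phosphonoacetate | CCOC(=O)CP(=O)(OCC)OCC | starting material
16 | ethyl (2E)-3-[(2R,3R)-3-[(3R)-2,6-dimethyl-2-(triethylsilyloxy)hept-5-en-3-yl]oxiran-2-yl]but-2-enoate | CC(C)=CC[C@H]([C@H]1O[C@@H]1/C(C)=C/C(=O)OCC)C(C)(C)O[Si](CC)(CC)CC | intermediate
17 | (2E)-3-[(2R,3R)-3-[(3R)-2,6-dimethyl-2-(triethylsilyloxy)hept-5-en-3-yl]oxiran-2-yl]but-2-en-1-ol | CC(C)=CC[C@H]([C@H]1O[C@@H]1/C(C)=C/CO)C(C)(C)O[Si](CC)(CC)CC | intermediate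
18 | (2E)-3-[(2R,3R)-3-[(3R)-2,6-dimethyl-2-(triethylsilyloxy)hept-5-en-3-yl]oxiran-2-yl]but-2-enal | CC(C)=CC[C@H]([C@H]1O[C@@H]1/C(C)=C/C=O)C(C)(C)O[Si](CC)(CC)CC | intermediate
19 | triethyl 3-methyl-4-phosphonocrotonate, ethyl (2E)-4-(diethoxyphosphoryl)-3-methylbut-2-enoate | CCOC(=O)/C=C(C)/CP(=O)(OCC)OCC | starting material
20 | ethyl (2E,4E,6E)-7-[(2R,3R)-3-[(3R)-2,6-dimethyl-2-(triethylsilyloxy)hept-5-en-3-yl]oxiran-2-yl]-3-methylocta-2,4,6-trienoate | CC(C)=CC[C@H]([C@H]1O[C@@H]1/C(C)=C/C=C/C(C)=C/C(=O)OCC)C(C)(C)O[Si](CC)(CC)CC | intermediate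
21 | (2E,4E,6E)-7-[(2R,3R)-3-[(3R)-2,6-dimethyl-2-(triethylsilyloxy)hept-5-en-3-yl]oxiran-2-yl]-3-methylocta-2,4,6-trien-1-ol | CC(C)=CC[C@H]([C@H]1O[C@@H]1/C(C)=C/C=C/C(C)=C/CO)C(C)(C)O[Si](CC)(CC)CC | intermediate
22 | (2E,4E,6E)-7-[(2R,3R)-3-[(3R)-2,6-dimethyl-2-(triethylsilyloxy)hept-5-en-3-yl]oxiran-2-yl]-3-methylocta-2,4,6-trienal | CC(C)=CC[C@H]([C@H]1O[C@@H]1/C(C)=C/C=C/C(C)=C/C=O)C(C)(C)O[Si](CC)(CC)CC | intermediate
23 | (R)-4-benzyl-1,3-oxazolidin-2-one | O=C1N[C@H](Cc2ccccc2)CO1 | starting material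
24 | (4R)-4-benzyl-3-(3-methylbut-2-enoyl)-1,3-oxazolidin-2-one | CC(C)=CC(=O)N1[C@H](Cc2ccccc2)COC1=O | intermediate
25 | (4R)-4-benzyl-3-[(2R)-5-methyl-2-(prop-1-en-2-yl)hex-4-enoyl]-1,3-oxazolidin-2-one | CC(C)=CC[C@@H](C(=O)N1[C@H](Cc2ccccc2)COC1=O)C(C)=C | intermediate
26 | (R)-lavandulol, (2R)-5-methyl-2-(prop-1-en-2-yl)hex-4-en-1-ol | CC(C)=CC[C@@H](CO)C(C)=C | intermediate
27 | (3S)-3-(hydroxymethyl)-2,6-dimethylheptane-2,6-diol | CC(C)(O)CC[C@@H](CO)C(C)(C)O | intermediate
28 | (3S)-2,6-dimethyl-2,6-bis(triethylsilyloxy)-3-[(triethylsilyloxy)methyl]heptane | CC[Si](CC)(CC)OC(C)(C)CC[C@@H](CO[Si](CC)(CC)CC)C(C)(C)O[Si](CC)(CC)CC | intermediate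
29 | (2R)-5-methyl-5-(triethylsilyloxy)-2-[2-(triethylsilyloxy)propan-2-yl]hexanal | CC[Si](CC)(CC)OC(C)(C)CC[C@@H](C=O)C(C)(C)O[Si](CC)(CC)CC | intermediate
30 | ethyl (2E,4E,6S)-3,9-dimethyl-9-(triethylsilyloxy)-6-[2-(triethylsilyloxy)propan-2-yl]deca-2,4-dienoate | CCOC(=O)/C=C(C)/C=C/[C@H](CCC(C)(C)O[Si](CC)(CC)CC)C(C)(C)O[Si](CC)(CC)CC | intermediate
31 | (2E,4E,6S)-3,9-dimethyl-9-(triethylsilyloxy)-6-[2-(triethylsilyloxy)propan-2-yl]deca-2,4-dien-1-ol | OC/C=C(C)/C=C/[C@H](CCC(C)(C)O[Si](CC)(CC)CC)C(C)(C)O[Si](CC)(CC)CC | intermediate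
32 | (2E,4E,6S)-3,9-dimethyl-9-(triethylsilyloxy)-6-[2-(triethylsilyloxy)propan-2-yl]deca-2,4-dienal | O=C/C=C(C)/C=C/[C@H](CCC(C)(C)O[Si](CC)(CC)CC)C(C)(C)O[Si](CC)(CC)CC | intermediate
33 | ethyl (2E,4E,6E,8E,10S)-3,7,13-trimethyl-13-(triethylsilyloxy)-10-[2-(triethylsilyloxy)propan-2-yl]tetradeca-2,4,6,8-tetraenoate | CCOC(=O)/C=C(C)/C=C/C=C(C)/C=C/[C@H](CCC(C)(C)O[Si](CC)(CC)CC)C(C)(C)O[Si](CC)(CC)CC | intermediate
34 | ethyl (2E,4E,6E,8E,10S)-13-hydroxy-10-(2-hydroxypropan-2-yl)-3,7,13-trimethyltetradeca-2,4,6,8-tetraenoate | CCOC(=O)/C=C(C)/C=C/C=C(C)/C=C/[C@H](CCC(C)(C)O)C(C)(C)O | intermediate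
35 | (2E,4E,6E,8E,10S)-10-(2-hydroxypropan-2-yl)-3,7,13-trimethyltetradeca-2,4,6,8-tetraene-1,13-diol | OC/C=C(C)/C=C/C=C(C)/C=C/[C@H](CCC(C)(C)O)C(C)(C)O | intermediate
36 | [(2E,4E,6E,8E,10S)-13-hydroxy-10-(2-hydroxypropan-2-yl)-3,7,13-trimethyltetradeca-2,4,6,8-tetraen-1-yl]triphenylphosphonium bromide | [Br-].c1ccccc1[P+](c1ccccc1)(c1ccccc1)C/C=C(C)/C=C/C=C(C)/C=C/[C@H](CCC(C)(C)O)C(C)(C)O | intermediate
37 | (2E,4E,6E)-2,7-dimethylocta-2,4,6-trienedial (C10 dialdehyde) | O=C/C(C)=C/C=C/C=C(C)/C=O | starting material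
38 | (2E,4E,6E,8E,10E,12E,14E,16E,18S)-21-hydroxy-18-(2-hydroxypropan-2-yl)-2,7,11,15,21-pentamethyldocosa-2,4,6,8,10,12,14,16-octaenal | O=C/C(C)=C/C=C/C=C(C)/C=C/C=C(C)/C=C/C=C(C)/C=C/[C@H](CCC(C)(C)O)C(C)(C)O | intermediate
39 | (2E,4E,6E,8E,10E,12E,14E,16E,18S)-18-(2-hydroxypropan-2-yl)-2,7,11,15,21-pentamethyldocosa-2,4,6,8,10,12,14,16-octaene-1,21-diol | OC/C(C)=C/C=C/C=C(C)/C=C/C=C(C)/C=C/C=C(C)/C=C/[C@H](CCC(C)(C)O)C(C)(C)O | intermediate
40 | [(2E,4E,6E,8E,10E,12E,14E,16E,18S)-21-hydroxy-18-(2-hydroxypropan-2-yl)-2,7,11,15,21-pentamethyldocosa-2,4,6,8,10,12,14,16-octaen-1-yl]triphenylphosphonium bromide | [Br-].c1ccccc1[P+](c1ccccc1)(c1ccccc1)C/C(C)=C/C=C/C=C(C)/C=C/C=C(C)/C=C/C=C(C)/C=C/[C@H](CCC(C)(C)O)C(C)(C)O | intermediate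
41 | target with its C1 tertiary hydroxyl (beside the prenyl-bearing centre) as the triethylsilyl ether; (2R,3R,4R,2′S), all-E | CC(C)=CC[C@H]([C@H]1O[C@@H]1/C(C)=C/C=C/C(C)=C/C=C/C(C)=C/C=C/C=C(C)/C=C/C=C(C)/C=C/C=C(C)/C=C/[C@H](CCC(C)(C)O)C(C)(C)O)C(C)(C)O[Si](CC)(CC)CC | intermediate
42 | CNP0268815.3: all-E C50 carotenoid; west end (2R)-CH(prenyl)(CMe2OH) on a (3R,4R)-trans-oxirane, east end (2′S)-CH(CH2CH2CMe2OH)(CMe2OH) | CC(C)=CC[C@H]([C@H]1O[C@@H]1/C(C)=C/C=C/C(C)=C/C=C/C(C)=C/C=C/C=C(C)/C=C/C=C(C)/C=C/C=C(C)/C=C/[C@H](CCC(C)(C)O)C(C)(C)O)C(C)(C)O | target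

## Step count and risks

Total step count: 33. Longest linear sequence: 18 steps (steps 16–31, then 32 and 33). The west branch (steps 1–15) joins at step 32.

Three steps most likely to fail:

Step 8 (organocatalytic chloroacetone aldol). Aldehyde 11 is very hindered and can epimerise or lose its β-silyloxy group under amine catalysis, and regio- or diastereocontrol may be poor. The fallback sets out from 11 and comes back to the route at 14, replacing steps 8 and 9. Wittig olefination of 11 with Ph3P=CHC(O)CH3 (toluene, 80 °C) gives the enone (3E,5R)-8-methyl-5-[2-(triethylsilyloxy)propan-2-yl]nona-3,7-dien-2-one F1. Catalytic asymmetric nucleophilic epoxidation of F1 (La(OiPr)3, (R)-BINOL, Ph3As=O, tBuOOH, 4 Å molecular sieves, THF, rt) then gives the trans-epoxy ketone 14; this is an oxa-Michael addition followed by ring closure, and (R)-BINOL is the enantiomer reported to give (αS,βR)-epoxy ketones.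

Step 10 (HWE on the epoxy methyl ketone). The E/Z ratio may be poor, and the ketone can enolise or the epoxide open under the basic conditions. The fallback sets out from 11 and comes back at 16, replacing steps 8–10. Ethyl (E)-4-bromo-3-methylbut-2-enoate is quaternised with tetrahydrothiophene (acetone, rt) to the sulfonium salt 1-[(2E)-4-ethoxy-2-methyl-4-oxobut-2-en-1-yl]thiolan-1-ium bromide F2. Its ester-stabilised ylide (Cs2CO3, CH2Cl2, rt) adds to 11 in the Felkin–Anh sense and closes to the trans-vinyl epoxide 16, with the (E)-trisubstituted alkene already in place.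

Step 32 (final Wittig union). The risks are Z isomers at C11=C12, which need heating that the vinyl epoxide may not stand, and sluggish reaction of the long ylide. The fallback sets out from 39 and comes back at 41, replacing steps 31 and 32 by an E-selective phosphonate olefination. Alcohol 39 is converted (MsCl, LiCl, 2,4,6-collidine, DMF, 0 °C) into the allylic chloride (2E,4E,6E,8E,10E,12E,14E,16E,18S)-1-chloro-18-(2-hydroxypropan-2-yl)-2,7,11,15,21-pentamethyldocosa-2,4,6,8,10,12,14,16-octaen-21-ol F3. Michaelis–Becker reaction with NaP(O)(OEt)2 (THF, 0 °C → rt) gives diethyl [(2E,4E,6E,8E,10E,12E,14E,16E,18S)-21-hydroxy-18-(2-hydroxypropan-2-yl)-2,7,11,15,21-pentamethyldocosa-2,4,6,8,10,12,14,16-octaen-1-yl]phosphonate F4. Its anion (NaN(SiMe3)2, 3.1 equiv, THF, −78 → 0 °C) condenses with aldehyde 22 to give 41 directly as the all-E isomer.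

Further compounds

F1 | step 8 | (3E,5R)-8-methyl-5-[2-(triethylsilyloxy)propan-2-yl]nona-3,7-dien-2-one | CC(C)=CC[C@H](/C=C/C(C)=O)C(C)(C)O[Si](CC)(CC)CC
F2 | step 10 | 1-[(2E)-4-ethoxy-2-methyl-4-oxobut-2-en-1-yl]thiolan-1-ium bromide | [Br-].CCOC(=O)/C=C(C)/C[S+]1CCCC1
F3 | step 32 | (2E,4E,6E,8E,10E,12E,14E,16E,18S)-1-chloro-18-(2-hydroxypropan-2-yl)-2,7,11,15,21-pentamethyldocosa-2,4,6,8,10,12,14,16-octaen-21-ol | ClC/C(C)=C/C=C/C=C(C)/C=C/C=C(C)/C=C/C=C(C)/C=C/[C@H](CCC(C)(C)O)C(C)(C)O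
F4 | step 32 | diethyl [(2E,4E,6E,8E,10E,12E,14E,16E,18S)-21-hydroxy-18-(2-hydroxypropan-2-yl)-2,7,11,15,21-pentamethyldocosa-2,4,6,8,10,12,14,16-octaen-1-yl]phosphonate | CCOP(=O)(OCC)C/C(C)=C/C=C/C=C(C)/C=C/C=C(C)/C=C/C=C(C)/C=C/[C@H](CCC(C)(C)O)C(C)(C)O
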